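Which form holds the most catalyst comes down to a comparison of stays: how long one catalyst molecule sits in each form during one round.

    partner + free catalyst → catalyst intermediate A (k1 = 3.02 L mol⁻¹ s⁻¹)
    catalyst intermediate A → catalyst intermediate B (k2 = 1.56 s⁻¹)
    catalyst intermediate B ⇌ by-product + catalyst intermediate C (K3 = 0.44 M, k3 = 1.39 s⁻¹)
    starting material + catalyst intermediate C ⇌ catalyst intermediate D (K4 = 96.0 L mol⁻¹, k4 = 108 L mol⁻¹ s⁻¹)
    catalyst intermediate D → free catalyst + target (k5 = 0.315 s⁻¹)
    free catalyst + by-product ⇌ idle complex, settled at all times (K6 = 110 L mol⁻¹)

starting material 0.10 M; partner 0.400 M; free catalyst 5.0 mM

- the form that holds most of the catalyst when 50% of the starting material are converted (free catalyst / catalyst intermediate A / catalyst intermediate C / catalyst intermediate D / catalyst intermediate B / idle complex)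
- its share of the catalyst then

Follow one catalyst molecule round the cycle at 50% conversion. As long as each form is made as fast as it is used up, each form's share of the catalyst goes in proportion to the time spent in it per completed round. Each round uses one starting material and one partner and releases one by-product. Neglecting what the catalyst holds, starting material stands at 0.0500 M, by-product at 0.0500 M and partner at 0.350 M.

Free catalyst waits for partner, so its stay is one over rate constant times partner:

free catalyst: 0.946 s

While it waits, it stays at balance with the idle complex, which stands outside the working round (off-cycle). The idle complex therefore holds m = the equilibrium constant of that balance times by-product = 5.50 times as much catalyst as the free form. The time per round spent in the idle complex, the parked time, is m times the stay as free catalyst: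

idle complex: 5.20 s

Intermediate A has one exit:

intermediate A: 0.641 s

At intermediate D the molecule forks. It goes on to target with a chance of 21.9% and otherwise falls back to intermediate C. The repeated visits add up to one over the rate constant of the forward exit:

intermediate D: 3.17 s

Those repeat visits also pass through intermediate C, and from there a trip can run back to intermediate B:

intermediate C: 0.847 s

intermediate B: 0.816 s

The round takes 11.6 s. The idle complex has the longest stay, so this reckoning names it, with 44.8% of the catalyst, against 27.3% for intermediate D.

The forecast named the idle complex at 44%, within 39% to 49%, on the ground that “that pool beats intermediate D”; its figure lies slightly below this reckoning.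

The simulation gives the idle complex at 43.6%.

The flask's shares at 1.39 min set the idle complex against intermediate D at a ratio of 1.55, while the parked time of 5.20 s against the stay of 3.17 s gives 1.64. At 2.50 min the flask holds 0.0726 M of by-product and partner at 81.1% of its charge, which reckons to a parked time of 8.15 s, a ratio of 2.57 to the same stay, and the flask then shows the idle complex at 52.0% and intermediate D at 20.4%, a ratio of 2.55.

The numbers were chosen freely.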